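Numbering (germacrane): ring C1–C10; lactone O on C6 and C7–C11(=C13)–C12(=O); C14 = formyl carbon on C10; C15 = CH2OH carbon on C4.
Key feature and first cut: in the five-membered lactone ring (O, C12, C11, C7, C6) the ring oxygen on C6 stands 1,4 to the C15 hydroxyl across C4=C5, and C11 is a vinylic carbon two bonds from C6. Cutting O–C6 and C11–C12 expels CO2 and leaves a C11 alkenyl anion equivalent beside a π-allyl unit C4–C5–C6, i.e. a 1-iodoethenyl group on C7 next to a C4/C15 spiro-epoxide conjugated with C5=C6.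
Further cuts, in order: C8 ester and protecting groups; C4–C15 (sulfur ylide on a C4 ketone); ring bond C4–C5 (Nozaki–Hiyama–Kishi); chain bond C9–C10 (alkenylmagnesium + α-alkoxy aldehyde); C7–C11 (alkynylalane + epoxy alcohol).
Forward: fragment A (C5–C9, C11, C13) and fragment B (C1–C4, C10, C14) are joined at C9–C10, the ten-membered carbocycle is closed at C4–C5, and the γ-lactone is the last ring, closed with CO2; ester and aldehyde are unveiled at the end.
Stereochemistry: C7 and C8 from a Sharpless epoxidation and anti opening of the epoxide; C9 from chelate-controlled addition; C6 and the C4=C5 geometry from the key step under control of C7 and the ring; C1=C10 geometry from a (Z)-2-iodo enal.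

Key step: step 18

Remark: compounds 19–21 (C4 carbinol) and 23 (spiro carbon C4) are carried as mixtures of epimers, because C4 becomes sp2 in steps 16 and 18; 1 and 9 are taken as catalogue compounds.

Step 1
Reactants: 1 (2E)-pent-2-en-4-yn-1-ol
Product: 3 (2E,4E)-5-iodopenta-2,4-dien-1-ol, via dienylzirconocene 2 (not isolated)
Conditions: Cp2Zr(H)Cl (2.2 equiv), THF, 0 °C to rt; then I2, 0 °C
Reagents that add atoms: iodine, II
Why: Hydrozirconation: after the first equivalent has been taken up by the hydroxyl group, Zr–H adds syn to the terminal alkyne with zirconium on the terminal carbon, and iodinolysis with retention gives the (4E)-iodo diene.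

Step 2
Reactants: 3 (2E,4E)-5-iodopenta-2,4-dien-1-ol
Product: 4 {(2R,3R)-3-[(E)-2-iodoethenyl]oxiran-2-yl}methanol
Conditions: Ti(OiPr)4 (10 mol%), D-(−)-diethyl tartrate (12 mol%), t-BuOOH, 4 Å molecular sieves, CH2Cl2, −20 °C
Reagents that add atoms: tert-butyl hydroperoxide, CC(C)(C)OO
Why: Sharpless asymmetric epoxidation: titanium binds the allylic alcohol so that only the adjacent alkene reacts (the iodo-substituted alkene is remote and deactivated), and the D-(−)-tartrate ligand sets both epoxide carbons (future C8, and C7 before its inversion).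

Step 3
Reactants: 4 {(2R,3R)-3-[(E)-2-iodoethenyl]oxiran-2-yl}methanol
Product: 5 (2S,3R,4E)-5-iodo-3-[(trimethylsilyl)ethynyl]pent-4-ene-1,2-diol
Conditions: Me3SiC≡CH, n-BuLi, toluene, −78 to 0 °C; Et2AlCl; then 4, 0 °C to rt (3 equiv of alane)
Reagents that add atoms: (trimethylsilyl)acetylene, C#C[Si](C)(C)C
Why: Ring opening of a 2,3-epoxy alcohol by a diethylalkynylalane: the aluminium alkoxide of the primary alcohol activates the epoxide and the alkynyl group attacks the distal, allylic carbon with inversion, which gives the anti relation of the C7 alkynyl group and the C8 oxygen.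

Step 4
Reactants: 5 (2S,3R,4E)-5-iodo-3-[(trimethylsilyl)ethynyl]pent-4-ene-1,2-diol
Product: 6 (4S)-4-[(1E,3R)-1-iodo-5-(trimethylsilyl)pent-1-en-4-yn-3-yl]-2-(4-methoxyphenyl)-1,3-dioxolane
Conditions: 4-MeOC6H4CH(OMe)2, PPTS (cat.), CH2Cl2, rt
Reagents that add atoms: 4-methoxybenzaldehyde dimethyl acetal, COc1ccc(cc1)C(OC)OC
Why: Acid-catalysed transacetalisation closes the five-membered 4-methoxybenzylidene acetal on the 1,2-diol; the acetal carbon forms unselectively and is lost as a stereocentre in the next step.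

Step 5
Reactants: 6 (4S)-4-[(1E,3R)-1-iodo-5-(trimethylsilyl)pent-1-en-4-yn-3-yl]-2-(4-methoxyphenyl)-1,3-dioxolane
Product: 7 (2S,3R,4E)-5-iodo-2-[(4-methoxybenzyl)oxy]-3-[(trimethylsilyl)ethynyl]pent-4-en-1-ol
Conditions: i-Bu2AlH (3 equiv), CH2Cl2, −78 to 0 °C; aq. potassium sodium tartrate
Reagents that add atoms: none
Why: Reductive acetal opening: aluminium coordinates the less hindered primary oxygen and hydride cleaves that C–O bond, so the PMB ether stays on the secondary C8 oxygen and the primary alcohol is freed.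

Step 6
Reactants: 7 (2S,3R,4E)-5-iodo-2-[(4-methoxybenzyl)oxy]-3-[(trimethylsilyl)ethynyl]pent-4-en-1-ol
Product: 8 (2S,3R,4E)-5-iodo-2-[(4-methoxybenzyl)oxy]-3-[(trimethylsilyl)ethynyl]pent-4-enal
Conditions: Dess–Martin periodinane, NaHCO3, CH2Cl2, 0 °C to rt; used at once
Reagents that add atoms: none
Why: Dess–Martin oxidation under buffered, non-basic conditions should give the α-alkoxy aldehyde without epimerisation at C8.

Step 7
Reactants: 9 4-{[tert-butyl(dimethyl)silyl]oxy}butanal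
Product: 10 (2E)-6-{[tert-butyl(dimethyl)silyl]oxy}hex-2-enal
Conditions: Ph3P=CHCHO, toluene, 80 °C
Reagents that add atoms: (triphenylphosphoranylidene)acetaldehyde, O=CC=P(c1ccccc1)(c1ccccc1)c1ccccc1
Why: Wittig olefination with the stabilised formylmethylene ylide gives the (E)-enal.

Step 8
Reactants: 10 (2E)-6-{[tert-butyl(dimethyl)silyl]oxy}hex-2-enal
Product: 11 (2Z)-6-{[tert-butyl(dimethyl)silyl]oxy}-2-iodohex-2-enal
Conditions: I2, K2CO3, DMAP (20 mol%), THF/H2O (1:1), rt
Reagents that add atoms: iodine, II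
Why: α-Iodination of the enal by a Morita–Baylis–Hillman-type sequence (conjugate addition of DMAP, iodination of the enolate, elimination); the thermodynamically preferred (Z)-2-iodo enal, with the chain trans to the formyl group, fixes the later C1=C10 geometry.

Step 9
Reactants: 11 (2Z)-6-{[tert-butyl(dimethyl)silyl]oxy}-2-iodohex-2-enal
Product: 12 tert-butyl{[(4Z)-5-iodo-6,6-dimethoxyhex-4-en-1-yl]oxy}dimethylsilane
Conditions: HC(OMe)3, MeOH, CeCl3·7H2O (10 mol%), rt
Reagents that add atoms: trimethyl orthoformate, COC(OC)OC; methanol, CO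
Why: Lewis acid-catalysed acetalisation of the aldehyde, mild enough to keep the silyl ether, masks C14 against the organometallic steps.

Step 10
Reactants: 12 tert-butyl{[(4Z)-5-iodo-6,6-dimethoxyhex-4-en-1-yl]oxy}dimethylsilane; 8 (2S,3R,4E)-5-iodo-2-[(4-methoxybenzyl)oxy]-3-[(trimethylsilyl)ethynyl]pent-4-enal
Product: 15 (1E,3R,4S,5S,6E)-10-{[tert-butyl(dimethyl)silyl]oxy}-6-(dimethoxymethyl)-1-iodo-4-[(4-methoxybenzyl)oxy]-3-[(trimethylsilyl)ethynyl]deca-1,6-dien-5-ol, via alkenyllithium 13 (not isolated), via alkenylmagnesium bromide 14 (not isolated)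
Conditions: 12 (1.4 equiv), t-BuLi (2.0 equiv per 12), Et2O, −78 °C; MgBr2·OEt2, −78 °C; then 8 (precomplexed with MgBr2·OEt2), CH2Cl2, −78 °C
Reagents that add atoms: none
Why: Iodine–lithium exchange with retention of alkene geometry, transmetalation to magnesium and Cram-chelate addition to the α-alkoxy aldehyde: magnesium bridges the aldehyde and PMB-ether oxygens and the alkenyl group adds to the face away from the C7 branch, which should give the 8,9-syn (9S) carbinol.

Step 11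
Reactants: 15 (1E,3R,4S,5S,6E)-10-{[tert-butyl(dimethyl)silyl]oxy}-6-(dimethoxymethyl)-1-iodo-4-[(4-methoxybenzyl)oxy]-3-[(trimethylsilyl)ethynyl]deca-1,6-dien-5-ol
Product: 16 tert-butyl{[(4E,6S,7S,8R,9E)-5-(dimethoxymethyl)-10-iodo-6-methoxy-7-[(4-methoxybenzyl)oxy]-8-[(trimethylsilyl)ethynyl]deca-4,9-dien-1-yl]oxy}dimethylsilane
Conditions: NaH, MeI, THF, 0 °C to rt
Reagents that add atoms: iodomethane, CI
Why: Williamson ether synthesis on the secondary allylic alkoxide installs the C9 methyl ether.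

Step 12
Reactants: 16 tert-butyl{[(4E,6S,7S,8R,9E)-5-(dimethoxymethyl)-10-iodo-6-methoxy-7-[(4-methoxybenzyl)oxy]-8-[(trimethylsilyl)ethynyl]deca-4,9-dien-1-yl]oxy}dimethylsilane
Product: 17 (4E,6S,7S,8R,9E)-5-(dimethoxymethyl)-8-ethynyl-10-iodo-6-methoxy-7-[(4-methoxybenzyl)oxy]deca-4,9-dien-1-ol
Conditions: Bu4NF, THF, 0 °C to rt
Reagents that add atoms: none
Why: Fluoride-mediated desilylation cleaves the primary TBS ether and the alkynyl carbon–silicon bond in one operation, exposing the C4 alcohol and the terminal alkyne.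

Step 13
Reactants: 17 (4E,6S,7S,8R,9E)-5-(dimethoxymethyl)-8-ethynyl-10-iodo-6-methoxy-7-[(4-methoxybenzyl)oxy]deca-4,9-dien-1-ol
Product: 18 (4E,6S,7S,8R,9E)-5-(dimethoxymethyl)-8-ethynyl-10-iodo-6-methoxy-7-[(4-methoxybenzyl)oxy]deca-4,9-dienal
Conditions: Dess–Martin periodinane, NaHCO3, CH2Cl2, 0 °C to rt
Reagents that add atoms: none
Why: Dess–Martin oxidation of the primary alcohol gives the aldehyde needed for ring closure.

Step 14
Reactants: 18 (4E,6S,7S,8R,9E)-5-(dimethoxymethyl)-8-ethynyl-10-iodo-6-methoxy-7-[(4-methoxybenzyl)oxy]deca-4,9-dienal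
Product: 19 (2E,4R,5S,6S,7E)-7-(dimethoxymethyl)-4-ethynyl-6-methoxy-5-[(4-methoxybenzyl)oxy]cyclodeca-2,7-dien-1-ol
Conditions: CrCl2 (10 equiv), NiCl2 (2 mol%), DMSO/THF, rt, slow addition to 0.003 M
Reagents that add atoms: none
Why: Nozaki–Hiyama–Kishi reaction: nickel inserts into the alkenyl carbon–iodine bond and the alkenylchromium species formed by transmetalation adds chemoselectively to the aldehyde with retention of the (E)-alkene, closing the ten-membered ring at C4–C5 under high dilution; the C4 carbinol forms as a mixture and is oxidised in step 16.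

Step 15
Reactants: 19 (2E,4R,5S,6S,7E)-7-(dimethoxymethyl)-4-ethynyl-6-methoxy-5-[(4-methoxybenzyl)oxy]cyclodeca-2,7-dien-1-ol
Product: 21 (2E,4S,5S,6S,7E)-7-(dimethoxymethyl)-4-(1-iodoethenyl)-6-methoxy-5-[(4-methoxybenzyl)oxy]cyclodeca-2,7-dien-1-ol, via alkenylalane 20 (not isolated)
Conditions: Ni(dppp)Cl2 (3 mol%), i-Bu2AlH (2.4 equiv), THF, rt; then I2, THF, 0 °C
Reagents that add atoms: iodine, II
Why: Nickel-catalysed Markovnikov (α-selective) hydroalumination of the terminal alkyne, after the first equivalent of hydride has deprotonated the hydroxyl group, puts aluminium on the internal carbon C11, and iodinolysis of the alkenyl–aluminium bond gives the 1-iodoethenyl group (the descriptor at the ring carbon changes by priority only).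

Step 16
Reactants: 21 (2E,4S,5S,6S,7E)-7-(dimethoxymethyl)-4-(1-iodoethenyl)-6-methoxy-5-[(4-methoxybenzyl)oxy]cyclodeca-2,7-dien-1-ol
Product: 22 (2E,4S,5S,6S,7E)-7-(dimethoxymethyl)-4-(1-iodoethenyl)-6-methoxy-5-[(4-methoxybenzyl)oxy]cyclodeca-2,7-dien-1-one
Conditions: Dess–Martin periodinane, NaHCO3, CH2Cl2, 0 °C to rt
Reagents that add atoms: none
Why: Dess–Martin oxidation of the allylic alcohol gives the C4 enone and removes the stereocentre formed in step 14.

Step 17
Reactants: 22 (2E,4S,5S,6S,7E)-7-(dimethoxymethyl)-4-(1-iodoethenyl)-6-methoxy-5-[(4-methoxybenzyl)oxy]cyclodeca-2,7-dien-1-one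
Product: 23 (4E,6S,7S,8S,9E)-9-(dimethoxymethyl)-6-(1-iodoethenyl)-8-methoxy-7-[(4-methoxybenzyl)oxy]-1-oxaspiro[2.9]dodeca-4,9-diene
Conditions: Me3S+ I− (1.5 equiv), KN(SiMe3)2 (1.4 equiv), THF, −20 to 0 °C
Reagents that add atoms: trimethylsulfonium iodide, C[S+](C)C.[I-]
Why: Corey–Chaykovsky epoxidation: dimethylsulfonium methylide adds 1,2 to the enone carbonyl and the betaine closes to the spiro vinyl epoxide, which brings in C15; the new spiro centre is formed without control and both epimers are used.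

Step 18
Reactants: 23 (4E,6S,7S,8S,9E)-9-(dimethoxymethyl)-6-(1-iodoethenyl)-8-methoxy-7-[(4-methoxybenzyl)oxy]-1-oxaspiro[2.9]dodeca-4,9-diene
Product: 26 (3aS,4S,5S,6E,10E,11aR)-6-(dimethoxymethyl)-10-(hydroxymethyl)-5-methoxy-4-[(4-methoxybenzyl)oxy]-3-methylidene-3a,4,5,8,9,11a-hexahydrocyclodeca[b]furan-2(3H)-one, via alkenyllithium 24 (not isolated), via lithium acrylate 25 (not isolated)
Conditions: t-BuLi (2.0 equiv), THF, −78 °C; CO2 (gas), −78 °C to rt; argon purge; Pd(PPh3)4 (10 mol%), THF, rt; aq. NH4Cl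
Reagents that add atoms: carbon dioxide, O=C=O
Why: Iodine–lithium exchange at C11 is faster than any attack on the epoxide at −78 °C and the alkenyllithium 24 adds to CO2 to give the lithium acrylate 25 (C11–C12 bond); zerovalent palladium then ionises the vinyl epoxide anti to the C4–O bond to a π-allyl complex over C4–C5–C6, and the tethered carboxylate attacks C6 from the face opposite to palladium (O–C6 bond), freeing the C15 alkoxide. The closest known reaction types are the carboxylation of alkenyllithium reagents and the palladium-catalysed 1,4-addition of carboxylates to vinyl epoxides (Tsuji–Trost allylic substitution), here run in one flask. The γ-lactone (O, C12, C11, C7, C6) closes in the 5-exo mode at the allyl terminus C6, whereas attack at C4 would need a seven-membered ring and a quaternary centre, so the 1,4-regiochemistry is secured by the tether. The new stereocentre C6 is controlled by C7: the ten-membered ring holds the C7–C8 bond on the periphery, H7 eclipses the allyl unit, and the carboxylate arm on the other face of C7 can reach only the face of C6 that gives the trans-fused (6R) lactone; the two epoxide epimers are expected to converge because the π-allyl faces exchange by attack of zerovalent palladium and because the allylic lactone can re-ionise, which should favour the more stable trans-fused product. The C4=C5 geometry (C6 trans to C15) should follow from ionisation in the rotamer with the ring carbon C3 anti and the CH2O group syn on the allyl unit, the usual outcome for 2-substituted vinyl epoxides. The step needs exchange at iodine before epoxide opening and substitution before β-hydride loss from the π-allyl complex; the low temperature, the removal of excess CO2 before the catalyst is added and the intramolecular nucleophile are meant to secure this.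

Step 19
Reactants: 26 (3aS,4S,5S,6E,10E,11aR)-6-(dimethoxymethyl)-10-(hydroxymethyl)-5-methoxy-4-[(4-methoxybenzyl)oxy]-3-methylidene-3a,4,5,8,9,11a-hexahydrocyclodeca[b]furan-2(3H)-one
Product: 27 (3aS,4S,5S,6E,10E,11aR)-6-(dimethoxymethyl)-5-methoxy-4-[(4-methoxybenzyl)oxy]-3-methylidene-10-{[(triethylsilyl)oxy]methyl}-3a,4,5,8,9,11a-hexahydrocyclodeca[b]furan-2(3H)-one
Conditions: Et3SiCl, imidazole, CH2Cl2, 0 °C
Reagents that add atoms: chlorotriethylsilane, CC[Si](Cl)(CC)CC
Why: Silylation of the only free hydroxyl group (primary, allylic) protects C15–OH during the ester exchange at C8.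

Step 20
Reactants: 27 (3aS,4S,5S,6E,10E,11aR)-6-(dimethoxymethyl)-5-methoxy-4-[(4-methoxybenzyl)oxy]-3-methylidene-10-{[(triethylsilyl)oxy]methyl}-3a,4,5,8,9,11a-hexahydrocyclodeca[b]furan-2(3H)-one
Product: 28 (3aR,4S,5S,6E,10E,11aR)-6-(dimethoxymethyl)-4-hydroxy-5-methoxy-3-methylidene-10-{[(triethylsilyl)oxy]methyl}-3a,4,5,8,9,11a-hexahydrocyclodeca[b]furan-2(3H)-one
Conditions: DDQ, CH2Cl2/pH 7 phosphate buffer, 0 °C to rt
Reagents that add atoms: none
Why: Oxidative cleavage of the PMB ether (benzylic hydride abstraction, hydrolysis of the oxocarbenium ion) frees C8–OH under buffered conditions that keep the acetal and the silyl ether (the descriptor at C3a changes by priority only).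

Step 21
Reactants: 28 (3aR,4S,5S,6E,10E,11aR)-6-(dimethoxymethyl)-4-hydroxy-5-methoxy-3-methylidene-10-{[(triethylsilyl)oxy]methyl}-3a,4,5,8,9,11a-hexahydrocyclodeca[b]furan-2(3H)-one
Product: 29 (3aS,4S,5S,6E,10E,11aR)-6-(dimethoxymethyl)-5-methoxy-3-methylidene-2-oxo-10-{[(triethylsilyl)oxy]methyl}-2,3,3a,4,5,8,9,11a-octahydrocyclodeca[b]furan-4-yl 2-methylprop-2-enoate
Conditions: methacryloyl chloride, Et3N, DMAP (cat.), CH2Cl2, 0 °C to rt
Reagents that add atoms: methacryloyl chloride, C=C(C)C(=O)Cl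
Why: DMAP-catalysed acylation of the secondary C8 alcohol installs the methacrylate with retention at C8.

Step 22
Reactants: 29 (3aS,4S,5S,6E,10E,11aR)-6-(dimethoxymethyl)-5-methoxy-3-methylidene-2-oxo-10-{[(triethylsilyl)oxy]methyl}-2,3,3a,4,5,8,9,11a-octahydrocyclodeca[b]furan-4-yl 2-methylprop-2-enoate
Product: 30 (3aS,4S,5S,6E,10E,11aR)-6-formyl-10-(hydroxymethyl)-5-methoxy-3-methylidene-2-oxo-2,3,3a,4,5,8,9,11a-octahydrocyclodeca[b]furan-4-yl 2-methylprop-2-enoate (CNP0114830.1)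
Conditions: AcOH/THF/H2O (3:1:1), rt
Reagents that add atoms: water, O
Why: Mild acid hydrolysis cleaves the triethylsilyl ether and the allylic dimethyl acetal (through an allyl-stabilised oxocarbenium ion) in one operation, giving the C15 alcohol and the C14 enal without touching the esters.

Compound list
1 | (2E)-pent-2-en-4-yn-1-ol | OC/C=C/C#C | starting material
2 | dienylzirconocene: O-zirconated (1E,3E)-5-hydroxypenta-1,3-dien-1-ylzirconocene chloride | Cl[Zr](C1C=CC=C1)(C1C=CC=C1)OC/C=C/C=C/[Zr](Cl)(C1C=CC=C1)C1C=CC=C1 | intermediate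
3 | (2E,4E)-5-iodopenta-2,4-dien-1-ol | OC/C=C/C=C/I | intermediate
4 | {(2R,3R)-3-[(E)-2-iodoethenyl]oxiran-2-yl}methanol | OC[C@H]1O[C@@H]1/C=C/I | intermediate
5 | (2S,3R,4E)-5-iodo-3-[(trimethylsilyl)ethynyl]pent-4-ene-1,2-diol | OC[C@@H](O)[C@@H](C#C[Si](C)(C)C)/C=C/I | intermediate
6 | (4S)-4-[(1E,3R)-1-iodo-5-(trimethylsilyl)pent-1-en-4-yn-3-yl]-2-(4-methoxyphenyl)-1,3-dioxolane (acetal carbon as a mixture) | COc1ccc(cc1)C1OC[C@@H](O1)[C@@H](C#C[Si](C)(C)C)/C=C/I | intermediate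
7 | (2S,3R,4E)-5-iodo-2-[(4-methoxybenzyl)oxy]-3-[(trimethylsilyl)ethynyl]pent-4-en-1-ol | OC[C@@H](OCc1ccc(OC)cc1)[C@@H](C#C[Si](C)(C)C)/C=C/I | intermediate
8 | (2S,3R,4E)-5-iodo-2-[(4-methoxybenzyl)oxy]-3-[(trimethylsilyl)ethynyl]pent-4-enal | O=C[C@@H](OCc1ccc(OC)cc1)[C@@H](C#C[Si](C)(C)C)/C=C/I | intermediate
9 | 4-{[tert-butyl(dimethyl)silyl]oxy}butanal | O=CCCCO[Si](C)(C)C(C)(C)C | starting material
10 | (2E)-6-{[tert-butyl(dimethyl)silyl]oxy}hex-2-enal | O=C/C=C/CCCO[Si](C)(C)C(C)(C)C | intermediate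
11 | (2Z)-6-{[tert-butyl(dimethyl)silyl]oxy}-2-iodohex-2-enal | O=C/C(I)=C/CCCO[Si](C)(C)C(C)(C)C | intermediate
12 | tert-butyl{[(4Z)-5-iodo-6,6-dimethoxyhex-4-en-1-yl]oxy}dimethylsilane | COC(OC)/C(I)=C/CCCO[Si](C)(C)C(C)(C)C | intermediate
13 | alkenyllithium: [(1E)-5-{[tert-butyl(dimethyl)silyl]oxy}-1-(dimethoxymethyl)pent-1-en-1-yl]lithium (lithium in place of iodine in 12, geometry retained) | COC(OC)/C([Li])=C/CCCO[Si](C)(C)C(C)(C)C | intermediate
14 | alkenylmagnesium bromide: bromo[(1Z)-5-{[tert-butyl(dimethyl)silyl]oxy}-1-(dimethoxymethyl)pent-1-en-1-yl]magnesium (geometry as in 13) | COC(OC)/C([Mg]Br)=C/CCCO[Si](C)(C)C(C)(C)C | intermediate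
15 | (1E,3R,4S,5S,6E)-10-{[tert-butyl(dimethyl)silyl]oxy}-6-(dimethoxymethyl)-1-iodo-4-[(4-methoxybenzyl)oxy]-3-[(trimethylsilyl)ethynyl]deca-1,6-dien-5-ol | CC(C)(C)[Si](C)(C)OCCC/C=C(/C(OC)OC)[C@H](O)[C@@H](OCc1ccc(OC)cc1)[C@@H](C#C[Si](C)(C)C)/C=C/I | intermediate
16 | tert-butyl{[(4E,6S,7S,8R,9E)-5-(dimethoxymethyl)-10-iodo-6-methoxy-7-[(4-methoxybenzyl)oxy]-8-[(trimethylsilyl)ethynyl]deca-4,9-dien-1-yl]oxy}dimethylsilane | CC(C)(C)[Si](C)(C)OCCC/C=C(/C(OC)OC)[C@H](OC)[C@@H](OCc1ccc(OC)cc1)[C@@H](C#C[Si](C)(C)C)/C=C/I | intermediate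
17 | (4E,6S,7S,8R,9E)-5-(dimethoxymethyl)-8-ethynyl-10-iodo-6-methoxy-7-[(4-methoxybenzyl)oxy]deca-4,9-dien-1-ol | OCCC/C=C(/C(OC)OC)[C@H](OC)[C@@H](OCc1ccc(OC)cc1)[C@@H](C#C)/C=C/I | intermediate
18 | (4E,6S,7S,8R,9E)-5-(dimethoxymethyl)-8-ethynyl-10-iodo-6-methoxy-7-[(4-methoxybenzyl)oxy]deca-4,9-dienal | O=CCC/C=C(/C(OC)OC)[C@H](OC)[C@@H](OCc1ccc(OC)cc1)[C@@H](C#C)/C=C/I | intermediate
19 | (2E,4R,5S,6S,7E)-7-(dimethoxymethyl)-4-ethynyl-6-methoxy-5-[(4-methoxybenzyl)oxy]cyclodeca-2,7-dien-1-ol (C1 carbinol as a mixture) | OC1CC/C=C(/C(OC)OC)[C@H](OC)[C@@H](OCc2ccc(OC)cc2)[C@@H](C#C)/C=C/1 | intermediate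
20 | alkenylalane: the 1-(diisobutylalumanyl)ethenyl derivative of 19 with the ring oxygen as its diisobutylaluminium alkoxide | CC(C)C[Al](CC(C)C)OC1CC/C=C(/C(OC)OC)[C@H](OC)[C@@H](OCc2ccc(OC)cc2)[C@@H](C(=C)[Al](CC(C)C)CC(C)C)/C=C/1 | intermediate
21 | (2E,4S,5S,6S,7E)-7-(dimethoxymethyl)-4-(1-iodoethenyl)-6-methoxy-5-[(4-methoxybenzyl)oxy]cyclodeca-2,7-dien-1-ol (C1 carbinol as a mixture) | OC1CC/C=C(/C(OC)OC)[C@H](OC)[C@@H](OCc2ccc(OC)cc2)[C@@H](C(=C)I)/C=C/1 | intermediate
22 | (2E,4S,5S,6S,7E)-7-(dimethoxymethyl)-4-(1-iodoethenyl)-6-methoxy-5-[(4-methoxybenzyl)oxy]cyclodeca-2,7-dien-1-one | O=C1CC/C=C(/C(OC)OC)[C@H](OC)[C@@H](OCc2ccc(OC)cc2)[C@@H](C(=C)I)/C=C/1 | intermediate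
23 | (4E,6S,7S,8S,9E)-9-(dimethoxymethyl)-6-(1-iodoethenyl)-8-methoxy-7-[(4-methoxybenzyl)oxy]-1-oxaspiro[2.9]dodeca-4,9-diene (spiro carbon as a mixture) | C1OC12CC/C=C(/C(OC)OC)[C@H](OC)[C@@H](OCc3ccc(OC)cc3)[C@@H](C(=C)I)/C=C/2 | intermediate
24 | alkenyllithium: {1-[(4E,6R,7S,8S,9E)-9-(dimethoxymethyl)-8-methoxy-7-[(4-methoxybenzyl)oxy]-1-oxaspiro[2.9]dodeca-4,9-dien-6-yl]ethenyl}lithium | C1OC12CC/C=C(/C(OC)OC)[C@H](OC)[C@@H](OCc3ccc(OC)cc3)[C@@H](C(=C)[Li])/C=C/2 | intermediate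
25 | lithium acrylate: lithium 2-[(4E,6R,7S,8S,9E)-9-(dimethoxymethyl)-8-methoxy-7-[(4-methoxybenzyl)oxy]-1-oxaspiro[2.9]dodeca-4,9-dien-6-yl]prop-2-enoate | C1OC12CC/C=C(/C(OC)OC)[C@H](OC)[C@@H](OCc3ccc(OC)cc3)[C@@H](C(=C)C(=O)[O-])/C=C/2.[Li+] | intermediate
26 | (3aS,4S,5S,6E,10E,11aR)-6-(dimethoxymethyl)-10-(hydroxymethyl)-5-methoxy-4-[(4-methoxybenzyl)oxy]-3-methylidene-3a,4,5,8,9,11a-hexahydrocyclodeca[b]furan-2(3H)-one | COc1ccc(CO[C@H]2[C@H]3C(=C)C(=O)O[C@@H]3/C=C(/CO)CC/C=C(/C(OC)OC)[C@@H]2OC)cc1 | intermediate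
27 | (3aS,4S,5S,6E,10E,11aR)-6-(dimethoxymethyl)-5-methoxy-4-[(4-methoxybenzyl)oxy]-3-methylidene-10-{[(triethylsilyl)oxy]methyl}-3a,4,5,8,9,11a-hexahydrocyclodeca[b]furan-2(3H)-one | COc1ccc(CO[C@H]2[C@H]3C(=C)C(=O)O[C@@H]3/C=C(/CO[Si](CC)(CC)CC)CC/C=C(/C(OC)OC)[C@@H]2OC)cc1 | intermediate
28 | (3aR,4S,5S,6E,10E,11aR)-6-(dimethoxymethyl)-4-hydroxy-5-methoxy-3-methylidene-10-{[(triethylsilyl)oxy]methyl}-3a,4,5,8,9,11a-hexahydrocyclodeca[b]furan-2(3H)-one | O[C@H]1[C@H]2C(=C)C(=O)O[C@@H]2/C=C(/CO[Si](CC)(CC)CC)CC/C=C(/C(OC)OC)[C@@H]1OC | intermediate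
29 | (3aS,4S,5S,6E,10E,11aR)-6-(dimethoxymethyl)-5-methoxy-3-methylidene-2-oxo-10-{[(triethylsilyl)oxy]methyl}-2,3,3a,4,5,8,9,11a-octahydrocyclodeca[b]furan-4-yl 2-methylprop-2-enoate | C=C(C)C(=O)O[C@H]1[C@H]2C(=C)C(=O)O[C@@H]2/C=C(/CO[Si](CC)(CC)CC)CC/C=C(/C(OC)OC)[C@@H]1OC | intermediate
30 | (3aS,4S,5S,6E,10E,11aR)-6-formyl-10-(hydroxymethyl)-5-methoxy-3-methylidene-2-oxo-2,3,3a,4,5,8,9,11a-octahydrocyclodeca[b]furan-4-yl 2-methylprop-2-enoate (CNP0114830.1) | C=C(C)C(=O)O[C@H]1[C@H]2C(=C)C(=O)O[C@@H]2/C=C(/CO)CC/C=C(/C=O)[C@@H]1OC | target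

Total step count: 22. Longest linear sequence: 19 steps (steps 1–6 and 10–22); fragment B takes steps 7–9.

Steps most likely to fail

Step 18 (key step). What may go wrong: the allylic substitution may proceed through the wrong π-allyl face or rotamer, giving the cis-fused lactone or the C4=C5 geometric isomer, or lithium iodide may open the epoxide before the catalyst is added. The fallback replaces the redox-neutral ionisation of an epoxide by an oxidative 1,4-difunctionalisation of a diene and sets out from 22. Wittig methylenation (Ph3P=CH2, THF, 0 °C) of the C4 ketone should give (1E,3S,4S,5S,6E)-6-(dimethoxymethyl)-3-(1-iodoethenyl)-5-methoxy-4-[(4-methoxybenzyl)oxy]-10-methylidenecyclodeca-1,6-diene F1. Iodine–lithium exchange (t-BuLi, THF, −78 °C), CO2 and a buffered work-up should give 2-[(1R,2S,3S,4E,9E)-4-(dimethoxymethyl)-3-methoxy-2-[(4-methoxybenzyl)oxy]-8-methylidenecyclodeca-4,9-dien-1-yl]prop-2-enoic acid F2. A palladium-catalysed 1,4-acyloxylactonisation of the conjugated diene (Pd(OAc)2, benzoquinone, LiOAc, AcOH/acetone, rt), in which the carboxylic acid adds to C6 of the diene bound to divalent palladium and acetate opens the resulting π-allyl complex at C15, should give [(3aS,4S,5S,6E,10E,11aR)-6-(dimethoxymethyl)-5-methoxy-4-[(4-methoxybenzyl)oxy]-3-methylidene-2-oxo-2,3,3a,4,5,8,9,11a-octahydrocyclodeca[b]furan-10-yl]methyl acetate F3. Mild methanolysis of the primary allylic acetate (K2CO3, MeOH, 0 °C) then gives 26, where the route continues with step 19.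

Step 14 (ring closure). What may go wrong: intermolecular coupling to oligomers or loss of iodine by protonation may outrun closure of the ten-membered ring.

Step 10 (fragment union). What may go wrong: poor facial selectivity if the open (Felkin–Anh) transition state competes with the chelate, giving the C9 epimer. The fallback replaces substrate-controlled addition by catalyst-controlled reduction and sets out from 15 obtained as a mixture of C9 epimers. Dess–Martin oxidation should give (1E,3R,4S,6Z)-10-{[tert-butyl(dimethyl)silyl]oxy}-6-(dimethoxymethyl)-1-iodo-4-[(4-methoxybenzyl)oxy]-3-[(trimethylsilyl)ethynyl]deca-1,6-dien-5-one F4. Corey–Bakshi–Shibata reduction ((S)-2-methyl-CBS-oxazaborolidine, catecholborane, toluene, −78 °C), with the alkenyl group as the larger substituent, should return 15 as the single (5S) alcohol.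

Further compounds
F1 | step 18 | (1E,3S,4S,5S,6E)-6-(dimethoxymethyl)-3-(1-iodoethenyl)-5-methoxy-4-[(4-methoxybenzyl)oxy]-10-methylidenecyclodeca-1,6-diene | C=C1CC/C=C(/C(OC)OC)[C@H](OC)[C@@H](OCc2ccc(OC)cc2)[C@@H](C(=C)I)/C=C/1
F2 | step 18 | 2-[(1R,2S,3S,4E,9E)-4-(dimethoxymethyl)-3-methoxy-2-[(4-methoxybenzyl)oxy]-8-methylidenecyclodeca-4,9-dien-1-yl]prop-2-enoic acid | C=C1CC/C=C(/C(OC)OC)[C@H](OC)[C@@H](OCc2ccc(OC)cc2)[C@@H](C(=C)C(=O)O)/C=C/1
F3 | step 18 | [(3aS,4S,5S,6E,10E,11aR)-6-(dimethoxymethyl)-5-methoxy-4-[(4-methoxybenzyl)oxy]-3-methylidene-2-oxo-2,3,3a,4,5,8,9,11a-octahydrocyclodeca[b]furan-10-yl]methyl acetate | COc1ccc(CO[C@H]2[C@H]3C(=C)C(=O)O[C@@H]3/C=C(/COC(C)=O)CC/C=C(/C(OC)OC)[C@@H]2OC)cc1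
F4 | step 10 | (1E,3R,4S,6Z)-10-{[tert-butyl(dimethyl)silyl]oxy}-6-(dimethoxymethyl)-1-iodo-4-[(4-methoxybenzyl)oxy]-3-[(trimethylsilyl)ethynyl]deca-1,6-dien-5-one | CC(C)(C)[Si](C)(C)OCCC/C=C(/C(OC)OC)C(=O)[C@@H](OCc1ccc(OC)cc1)[C@@H](C#C[Si](C)(C)C)/C=C/I
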